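**Retrosynthetic overview**
1. Feature: in the dihydronaphthalenedione ring, C2 (Cl, CH3) is α to the C1 ketone (peri to the C8 hydroxyl) and the carbinol C3 is α to the C4 ketone. The C2–C3 bond between the two quaternary carbons is therefore an aldol bond joining an α-chloro ketone enol on C8a to the C3 carbonyl of an aryl 1,2-diketone on C4a.
2. The only ring formed (C1–C2–C3–C4–C4a–C8a) is closed last, at C2–C3, by a copper(II)–bis(oxazoline)-catalysed intramolecular Mukaiyama aldol of the (Z)-chloro enol silane with the chelated diketone; desilylation ends the route.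
3. The diketone is carried at the acyloin level (C3–OSiEt3) and unveiled only after every enolisable site is silylated, by positive-bromine oxidation of the enediol bis(silyl) ether. A thioketal at C3 is avoided because its removal would not spare a trimethylsilyl enol ether and three trisubstituted alkenes.
4. Arene: 5-bromoresorcinol is formylated (C1), 1-chloroethyllithium adds (C2, Cl, CH3), then Br/Li exchange at C4a and acylation by the side-chain α-silyloxy Weinreb amide form C4a–C4.
5. Side chain: deconjugative α-geranylation of methyl 3-methylbut-2-enoate, isomerisation, reduction and bromination, then alkylation of a glycolate enolate (C3–CH2).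

Key step: step 15

Assumption: the face of C3 opened by the copper chelate is assigned from the si-face addition known for the (S,S)-tert-butyl complex with chelated pyruvates. Because the incoming C2 outranks C4, that face would give 3R, so the (R,R) ligand is used; its antipode is used if the first cyclisation shows the opposite sense.
Remark: 7, 11 and 19–24 are racemic (7, 23, 24 as diastereomer mixtures). 26 is achiral, so both stereocentres of the target arise in step 15.

**Step 1**
Reactants: 1 5-bromoresorcinol
Product: 3 2-bromo-4,6-dihydroxybenzaldehyde, via aryl iminium chloride 2 (not isolated)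
Conditions: POCl3, DMF, MeCN, −15 °C → rt; then H2O, 50 °C
Reagents that add atoms: N,N-dimethylformamide CN(C)C=O; water O
Why: Vilsmeier–Haack formylation of a 5-substituted resorcinol should go para to one hydroxyl and ortho to the other, next to the 5-substituent, which places the formyl carbon (future C1) on the future C8a beside the bromine on C4a.

**Step 2**
Reactants: 3 2-bromo-4,6-dihydroxybenzaldehyde
Product: 4 2-bromo-4,6-bis(triisopropylsilyloxy)benzaldehyde
Conditions: TIPSOTf, 2,6-lutidine, CH2Cl2, 0 °C → rt
Reagents that add atoms: triisopropylsilyl trifluoromethanesulfonate CC(C)[Si](OS(=O)(=O)C(F)(F)F)(C(C)C)C(C)C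
Why: Silyl triflate O-silylation should protect both phenols including the hydrogen-bonded ortho one; triisopropylsilyl is chosen because it resists organolithiums and the 1,5 O→O shift to the benzylic alkoxide formed in steps 3 and 11.

**Step 3**
Reactants: 4 2-bromo-4,6-bis(triisopropylsilyloxy)benzaldehyde; 5 1-bromo-1-chloroethane
Product: 7 1-[2-bromo-4,6-bis(triisopropylsilyloxy)phenyl]-2-chloropropan-1-ol (racemic diastereomer mixture), via 1-chloroethyllithium 6 (not isolated)
Conditions: 5, n-BuLi, THF/Et2O/pentane, −110 °C; then 4, −110 → −90 °C; AcOH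
Reagents that add atoms: none
Why: Bromine–lithium exchange gives the α-chloroalkyllithium carbenoid, which should add to the aldehyde faster than it decomposes at −110 °C (carbenoid addition to a carbonyl group); the aryl bromide survives because no butyllithium remains, and both new stereocentres are erased later.

**Step 4**
Reactants: 8 methyl 3-methylbut-2-enoate; 9 geranyl bromide
Product: 11 methyl 2-[(2E)-3,7-dimethylocta-2,6-dien-1-yl]-3-methylbut-3-enoate (racemic), via lithium dienolate 10 (not isolated)
Conditions: LDA, THF, DMPU, −78 °C; then 9, −78 → 0 °C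
Reagents that add atoms: none
Why: γ-Deprotonation gives the extended dienolate, which should be alkylated at its α-carbon by the allylic bromide (deconjugative SN2 α-alkylation) without touching the E alkene of the geranyl unit.

**Step 5**
Reactants: 11 methyl 2-[(2E)-3,7-dimethylocta-2,6-dien-1-yl]-3-methylbut-3-enoate
Product: 12 methyl 2-[(2E)-3,7-dimethylocta-2,6-dien-1-yl]-3-methylbut-2-enoate
Conditions: NaOMe (cat.), MeOH, 60 °C
Reagents that add atoms: none
Why: Base-mediated equilibration through the dienolate should move the 1,1-disubstituted alkene into conjugation as the tetrasubstituted enoate; any remaining β,γ-isomer is separated and resubmitted.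

**Step 6**
Reactants: 12 methyl 2-[(2E)-3,7-dimethylocta-2,6-dien-1-yl]-3-methylbut-2-enoate
Product: 13 (4E)-5,9-dimethyl-2-(propan-2-ylidene)deca-4,8-dien-1-ol
Conditions: DIBAL-H, CH2Cl2, −78 → 0 °C; Rochelle salt
Reagents that add atoms: none
Why: 1,2-Reduction of the enoate by DIBAL-H should give the allylic alcohol and leave the isolated trisubstituted alkenes alone.

**Step 7**
Reactants: 13 (4E)-5,9-dimethyl-2-(propan-2-ylidene)deca-4,8-dien-1-ol
Product: 15 (5E)-3-(bromomethyl)-2,6,10-trimethylundeca-2,5,9-triene, via allylic mesylate 14 (not isolated)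
Conditions: MsCl, Et3N, THF, −40 °C; then LiBr, −40 → 0 °C
Reagents that add atoms: lithium bromide [Li+].[Br-]
Why: SN2 displacement of the primary allylic mesylate by bromide should give the primary bromide, since the SN2′ isomer would carry bromine on a tertiary carbon and a less substituted alkene; 15 is used without storage.

**Step 8**
Reactants: 16 ethyl glycolate
Product: 17 ethyl 2-(triethylsilyloxy)acetate
Conditions: TESCl, imidazole, CH2Cl2, 0 °C → rt
Reagents that add atoms: chlorotriethylsilane CC[Si](Cl)(CC)CC
Why: Standard silylation of a primary alcohol; the triethylsilyl ether keeps C3 at the alcohol oxidation level and is later lost cleanly as Et3SiBr.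

**Step 9**
Reactants: 17 ethyl 2-(triethylsilyloxy)acetate; 15 (5E)-3-(bromomethyl)-2,6,10-trimethylundeca-2,5,9-triene
Product: 19 ethyl (6E)-7,11-dimethyl-4-(propan-2-ylidene)-2-(triethylsilyloxy)dodeca-6,10-dienoate (racemic), via lithium enolate 18 (not isolated)
Conditions: LDA, THF, −78 °C; then 15, DMPU, −78 → −20 °C
Reagents that add atoms: none
Why: SN2 alkylation of the α-silyloxy ester enolate at the primary allylic carbon should form the C3–CH2 bond; C3 is racemic here and becomes sp2 in step 13.

**Step 10**
Reactants: 19 ethyl (6E)-7,11-dimethyl-4-(propan-2-ylidene)-2-(triethylsilyloxy)dodeca-6,10-dienoate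
Product: 20 (6E)-N-methoxy-N,7,11-trimethyl-4-(propan-2-ylidene)-2-(triethylsilyloxy)dodeca-6,10-dienamide
Conditions: MeNHOMe·HCl, i-PrMgCl, THF, −20 → 0 °C
Reagents that add atoms: N,O-dimethylhydroxylamine hydrochloride CNOC.Cl
Why: Aminolysis of the ester by the chloromagnesium amide (Weinreb amide formation) should proceed at low temperature without loss of the silyl ether or migration of the tetrasubstituted alkene.

**Step 11**
Reactants: 7 1-[2-bromo-4,6-bis(triisopropylsilyloxy)phenyl]-2-chloropropan-1-ol; 20 (6E)-N-methoxy-N,7,11-trimethyl-4-(propan-2-ylidene)-2-(triethylsilyloxy)dodeca-6,10-dienamide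
Product: 23 (6E)-1-[2-(2-chloro-1-hydroxypropyl)-3,5-bis(triisopropylsilyloxy)phenyl]-7,11-dimethyl-4-(propan-2-ylidene)-2-(triethylsilyloxy)dodeca-6,10-dien-1-one (diastereomer mixture in equilibrium with its lactol), via aryllithium alkoxide 21 (not isolated), via lithium hemiaminal 22 (not isolated)
Conditions: 7, MeLi (1 equiv), THF, −78 °C; t-BuLi (2 equiv), −78 °C; then 20, −78 °C; AcOH, −78 °C
Reagents that add atoms: none
Why: With the carbinol protected as its alkoxide, bromine–lithium exchange gives the aryllithium at C4a (meta to both silyloxy groups, so no retro-Brook shift), which should add to the Weinreb amide and give the C4 ketone after collapse of the chelated adduct; at −78 °C the alkoxide should not close to the epoxide nor the aryllithium displace the secondary chloride.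

**Step 12**
Reactants: 23 (6E)-1-[2-(2-chloro-1-hydroxypropyl)-3,5-bis(triisopropylsilyloxy)phenyl]-7,11-dimethyl-4-(propan-2-ylidene)-2-(triethylsilyloxy)dodeca-6,10-dien-1-one
Product: 24 (6E)-1-[2-(2-chloropropanoyl)-3,5-bis(triisopropylsilyloxy)phenyl]-7,11-dimethyl-4-(propan-2-ylidene)-2-(triethylsilyloxy)dodeca-6,10-dien-1-one
Conditions: Dess–Martin periodinane, pyridine, CH2Cl2, 0 °C → rt
Reagents that add atoms: none
Why: Dess–Martin oxidation of the benzylic carbinol, through the open hydroxy ketone in equilibrium with the lactol, should give the α-chloro ketone under buffered conditions that leave alkenes and silyl ethers alone.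

**Step 13**
Reactants: 24 (6E)-1-[2-(2-chloropropanoyl)-3,5-bis(triisopropylsilyloxy)phenyl]-7,11-dimethyl-4-(propan-2-ylidene)-2-(triethylsilyloxy)dodeca-6,10-dien-1-one
Product: 25 (6E)-1-{2-[(1Z)-2-chloro-1-(trimethylsilyloxy)prop-1-en-1-yl]-3,5-bis(triisopropylsilyloxy)phenyl}-7,11-dimethyl-4-(propan-2-ylidene)-2-(triethylsilyloxy)-1-(trimethylsilyloxy)dodeca-1,6,10-triene
Conditions: TMSCl (5 equiv), LiHMDS (3 equiv), THF, −78 °C (in situ quench), then → −20 °C; pentane, filtration under argon
Reagents that add atoms: chlorotrimethylsilane C[Si](C)(C)Cl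
Why: Kinetic amide enolisation with internal silyl quench should first deprotonate the more acidic α-chloro ketone through a closed transition state in which lithium bridges the carbonyl oxygen and chlorine (chlorine cis to oxygen, Z), and then remove the only α-hydrogen of the C4 ketone (C3–H) to give the enediol bis(silyl) ether, whose own geometry is of no consequence.

**Step 14**
Reactants: 25 (6E)-1-{2-[(1Z)-2-chloro-1-(trimethylsilyloxy)prop-1-en-1-yl]-3,5-bis(triisopropylsilyloxy)phenyl}-7,11-dimethyl-4-(propan-2-ylidene)-2-(triethylsilyloxy)-1-(trimethylsilyloxy)dodeca-1,6,10-triene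
Product: 26 (6E)-1-{2-[(1Z)-2-chloro-1-(trimethylsilyloxy)prop-1-en-1-yl]-3,5-bis(triisopropylsilyloxy)phenyl}-7,11-dimethyl-4-(propan-2-ylidene)dodeca-6,10-diene-1,2-dione
Conditions: NBS (1.0 equiv), THF, −78 °C, dark; pentane, cold aq. NaHCO3; used at once
Reagents that add atoms: none
Why: Positive-bromine oxidation of an acyloin-derived enediol bis(silyl) ether to the 1,2-diketone (bromine is the documented oxidant; NBS is the milder Br+ donor) should occur at the doubly oxygenated alkene, by far the most nucleophilic π bond, with loss of both silyl groups, while the hindered chlorine-bearing enol silane and the trisubstituted alkenes are spared by one equivalent at −78 °C.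

**Step 15**
Reactants: 26 (6E)-1-{2-[(1Z)-2-chloro-1-(trimethylsilyloxy)prop-1-en-1-yl]-3,5-bis(triisopropylsilyloxy)phenyl}-7,11-dimethyl-4-(propan-2-ylidene)dodeca-6,10-diene-1,2-dione
Product: 27 (2R,3S)-2-chloro-3-[(4E)-5,9-dimethyl-2-(propan-2-ylidene)deca-4,8-dien-1-yl]-2-methyl-6,8-bis(triisopropylsilyloxy)-3-(trimethylsilyloxy)-2,3-dihydronaphthalene-1,4-dione
Conditions: [Cu((R,R)-t-Bu-box)](OTf)2 (15 mol %), CH2Cl2/THF, −78 → −30 °C
Reagents that add atoms: none
Why: Proposed new method: the copper(II)–bis(oxazoline) should bind the s-cis diketone through O3 and O4, the tethered enol silane adds through C2 to the activated C3 carbonyl, and transfer of the trimethylsilyl group from the C1 oxocarbenium oxygen to the copper alkoxide releases the catalyst and gives the C3 silyl ether, so that no free alkoxide can displace the neighbouring chloride. The closest known reaction is the intermolecular copper(II)–bis(oxazoline) Mukaiyama aldol of enol silanes with pyruvates and 2,3-diones; an intramolecular version with a tetrasubstituted α-chloro enol silane is not known. The six-membered ring closes in a 6-(enolendo)-exo-trig mode, whereas attack on the C4 carbonyl would be a disfavoured 5-(enolendo)-exo-trig closure. C3 is set by the ligand, which shields one face of the chelated C3 carbonyl; the (R,R) ligand is chosen so that C2 adds to the re face, giving 3S. C2 is set relative to C3 by the enol geometry: in the half-chair transition state the groups cis to the arene on the enol (CH3) and on the chelated ketone (the side-chain CH2) both become axial and hence trans, so the Z enol silane places chlorine cis to the side chain and trans to oxygen (2R). The step needs aldol addition to outrun Lewis-acid enolisation of the C3 ketone towards its allylic CH2, which low temperature, absence of base and the intramolecular rate should secure, and it needs the Z geometry made in step 13.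

**Step 16**
Reactants: 27 (2R,3S)-2-chloro-3-[(4E)-5,9-dimethyl-2-(propan-2-ylidene)deca-4,8-dien-1-yl]-2-methyl-6,8-bis(triisopropylsilyloxy)-3-(trimethylsilyloxy)-2,3-dihydronaphthalene-1,4-dione
Product: 28 (2R,3S)-2-chloro-3-[(4E)-5,9-dimethyl-2-(propan-2-ylidene)deca-4,8-dien-1-yl]-3,6,8-trihydroxy-2-methyl-2,3-dihydronaphthalene-1,4-dione (CNP0351608.1)
Conditions: TBAF, AcOH (1:1.2), THF, 0 °C
Reagents that add atoms: none
Why: Acetic acid-buffered fluoride should cleave the two aryl silyl ethers and the tertiary trimethylsilyl ether without leaving a free C3 alkoxide that could close onto C2 as an epoxide or undergo retro-aldol cleavage; both stereocentres are quaternary and cannot epimerise.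

**Compound list**
1 | 5-bromoresorcinol | Oc1cc(O)cc(Br)c1 | starting material
2 | N-[(2-bromo-4,6-dihydroxyphenyl)methylidene]-N-methylmethanaminium chloride | C[N+](C)=Cc1c(Br)cc(O)cc1O.[Cl-] | intermediate (not isolated)
3 | 2-bromo-4,6-dihydroxybenzaldehyde | O=Cc1c(Br)cc(O)cc1O | intermediate
4 | 2-bromo-4,6-bis(triisopropylsilyloxy)benzaldehyde | O=Cc1c(Br)cc(O[Si](C(C)C)(C(C)C)C(C)C)cc1O[Si](C(C)C)(C(C)C)C(C)C | intermediate
5 | 1-bromo-1-chloroethane | CC(Cl)Br | starting material
6 | 1-chloroethyllithium | CC(Cl)[Li] | intermediate (not isolated)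
7 | 1-[2-bromo-4,6-bis(triisopropylsilyloxy)phenyl]-2-chloropropan-1-ol (racemic, both diastereomers) | CC(Cl)C(O)c1c(Br)cc(O[Si](C(C)C)(C(C)C)C(C)C)cc1O[Si](C(C)C)(C(C)C)C(C)C | intermediate
8 | methyl 3-methylbut-2-enoate | COC(=O)C=C(C)C | starting material
9 | geranyl bromide | CC(C)=CCC/C(C)=C/CBr | starting material
10 | lithium 1-methoxy-3-methylbuta-1,3-dien-1-olate | COC(O[Li])=CC(C)=C | intermediate (not isolated)
11 | methyl 2-[(2E)-3,7-dimethylocta-2,6-dien-1-yl]-3-methylbut-3-enoate (racemic) | COC(=O)C(C/C=C(\C)CCC=C(C)C)C(C)=C | intermediate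
12 | methyl 2-[(2E)-3,7-dimethylocta-2,6-dien-1-yl]-3-methylbut-2-enoate | COC(=O)C(C/C=C(\C)CCC=C(C)C)=C(C)C | intermediate
13 | (4E)-5,9-dimethyl-2-(propan-2-ylidene)deca-4,8-dien-1-ol | OCC(C/C=C(\C)CCC=C(C)C)=C(C)C | intermediate
14 | (4E)-5,9-dimethyl-2-(propan-2-ylidene)deca-4,8-dien-1-yl methanesulfonate | CS(=O)(=O)OCC(C/C=C(\C)CCC=C(C)C)=C(C)C | intermediate (not isolated)
15 | (5E)-3-(bromomethyl)-2,6,10-trimethylundeca-2,5,9-triene | BrCC(C/C=C(\C)CCC=C(C)C)=C(C)C | intermediate
16 | ethyl glycolate | CCOC(=O)CO | starting material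
17 | ethyl 2-(triethylsilyloxy)acetate | CCOC(=O)CO[Si](CC)(CC)CC | intermediate
18 | lithium 1-ethoxy-2-(triethylsilyloxy)ethen-1-olate | CCOC(O[Li])=CO[Si](CC)(CC)CC | intermediate (not isolated)
19 | ethyl (6E)-7,11-dimethyl-4-(propan-2-ylidene)-2-(triethylsilyloxy)dodeca-6,10-dienoate (racemic) | CCOC(=O)C(O[Si](CC)(CC)CC)CC(C/C=C(\C)CCC=C(C)C)=C(C)C | intermediate
20 | (6E)-N-methoxy-N,7,11-trimethyl-4-(propan-2-ylidene)-2-(triethylsilyloxy)dodeca-6,10-dienamide (racemic) | CON(C)C(=O)C(O[Si](CC)(CC)CC)CC(C/C=C(\C)CCC=C(C)C)=C(C)C | intermediate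
21 | lithium 1-[2-lithio-4,6-bis(triisopropylsilyloxy)phenyl]-2-chloropropan-1-olate | CC(Cl)C(O[Li])c1c([Li])cc(O[Si](C(C)C)(C(C)C)C(C)C)cc1O[Si](C(C)C)(C(C)C)C(C)C | intermediate (not isolated)
22 | dilithium tetrahedral adduct of 21 and 20 | CC(Cl)C(O[Li])c1c(O[Si](C(C)C)(C(C)C)C(C)C)cc(O[Si](C(C)C)(C(C)C)C(C)C)cc1C(O[Li])(N(C)OC)C(O[Si](CC)(CC)CC)CC(C/C=C(\C)CCC=C(C)C)=C(C)C | intermediate (not isolated)
23 | (6E)-1-[2-(2-chloro-1-hydroxypropyl)-3,5-bis(triisopropylsilyloxy)phenyl]-7,11-dimethyl-4-(propan-2-ylidene)-2-(triethylsilyloxy)dodeca-6,10-dien-1-one (diastereomer mixture) | CC(Cl)C(O)c1c(O[Si](C(C)C)(C(C)C)C(C)C)cc(O[Si](C(C)C)(C(C)C)C(C)C)cc1C(=O)C(O[Si](CC)(CC)CC)CC(C/C=C(\C)CCC=C(C)C)=C(C)C | intermediate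
24 | (6E)-1-[2-(2-chloropropanoyl)-3,5-bis(triisopropylsilyloxy)phenyl]-7,11-dimethyl-4-(propan-2-ylidene)-2-(triethylsilyloxy)dodeca-6,10-dien-1-one (diastereomer mixture) | CC(Cl)C(=O)c1c(O[Si](C(C)C)(C(C)C)C(C)C)cc(O[Si](C(C)C)(C(C)C)C(C)C)cc1C(=O)C(O[Si](CC)(CC)CC)CC(C/C=C(\C)CCC=C(C)C)=C(C)C | intermediate
25 | tris(silyl) ether: (Z)-chloro enol silane with enediol bis(silyl) ether | C/C(Cl)=C(/O[Si](C)(C)C)c1c(O[Si](C(C)C)(C(C)C)C(C)C)cc(O[Si](C(C)C)(C(C)C)C(C)C)cc1C(O[Si](C)(C)C)=C(O[Si](CC)(CC)CC)CC(C/C=C(\C)CCC=C(C)C)=C(C)C | intermediate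
26 | aryl 1,2-diketone with ortho (Z)-2-chloro-1-(trimethylsilyloxy)prop-1-enyl group (key-step precursor) | C/C(Cl)=C(/O[Si](C)(C)C)c1c(O[Si](C(C)C)(C(C)C)C(C)C)cc(O[Si](C(C)C)(C(C)C)C(C)C)cc1C(=O)C(=O)CC(C/C=C(\C)CCC=C(C)C)=C(C)C | intermediate
27 | (2R,3S)-2-chloro-3-[(4E)-5,9-dimethyl-2-(propan-2-ylidene)deca-4,8-dien-1-yl]-2-methyl-6,8-bis(triisopropylsilyloxy)-3-(trimethylsilyloxy)-2,3-dihydronaphthalene-1,4-dione | CC(C)=CCC/C(C)=C/CC(C[C@]1(O[Si](C)(C)C)C(=O)c2cc(O[Si](C(C)C)(C(C)C)C(C)C)cc(O[Si](C(C)C)(C(C)C)C(C)C)c2C(=O)[C@]1(C)Cl)=C(C)C | intermediate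
28 | (2R,3S)-2-chloro-3-[(4E)-5,9-dimethyl-2-(propan-2-ylidene)deca-4,8-dien-1-yl]-3,6,8-trihydroxy-2-methyl-2,3-dihydronaphthalene-1,4-dione | CC(C)=CCC/C(C)=C/CC(C[C@]1(O)C(=O)c2cc(O)cc(O)c2C(=O)[C@]1(C)Cl)=C(C)C | target

**Step count**
Total: 16 steps (arene branch 3, side-chain branch 4, glycolate branch 3, common part 6).
Longest linear sequence: 12 steps (steps 4–7 and 9–16).

**Steps most likely to fail**

Step 15 (proposed new method). The copper chelate may discriminate the faces of C3 poorly in the intramolecular setting, turnover may stall at the hindered silyl transfer, the Lewis acid may enolise the C3 ketone or move the side-chain alkene into conjugation, and reaction through the non-chelated s-trans diketone would erode the diastereoselectivity. The fallback sets out from 26 and comes back at 28. Cyclisation with TiCl4 (CH2Cl2, −78 °C) is the classical Mukaiyama aldol to a ketone; titanium chelates the diketone and should keep the same relative configuration. Aqueous work-up should give the racemic tertiary alcohol, that is the (2R,3S) bis(triisopropylsilyl) ether F1 together with its enantiomer F2. These are separated by preparative HPLC on a chiral stationary phase, and F1 is desilylated under the conditions of step 16 to give 28.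

Step 14. The oxidant may also brominate the chloro enol silane or the trisubstituted alkenes, the silyl by-products may silylate the acidic diketone, and the trimethylsilyl enol ether may hydrolyse during isolation. The fallback sets out from 24 and comes back at 26. Only the more acidic α-chloro ketone is enolised and silylated (LiHMDS 1.05 equiv, TMSCl in situ, THF, −78 °C) to give the mono(enol silane) F3. Its potassium enolate at C3 (KHMDS, THF, −78 °C) is added to 2-(phenylsulfonyl)-3-phenyloxaziridine at −78 °C and quenched cold with AcOH. The α-oxygenated hemiketal should lose triethylsilanolate to give 26. Chemoselectivity then rests on an enolate against neutral π bonds and no longer on a ranking of neutral alkenes.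

Step 13. Enolisation of the α-chloro ketone may give an E/Z mixture, the second enolisation at C3 may stay incomplete, and the enolate oxygen may add to the neighbouring ketone or a silyl group may migrate before trapping. The fallback sets out from 7 and comes back at 25. Dess–Martin oxidation of 7 gives the α-chloro ketone F4, which has a single enolisable position. LiHMDS/TMSCl gives the enol silane F5, whose geometry can be assigned and whose isomers can be separated at this simple stage. Bromine–lithium exchange (t-BuLi, Et2O, −100 °C, where 1,4 O→C silyl shift is slow) and acylation with 20 gives the mono(enol silane) F3, and KHMDS/TMSCl then gives 25.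

**Further compounds**
F1 | step 15 | (2R,3S)-2-chloro-3-[(4E)-5,9-dimethyl-2-(propan-2-ylidene)deca-4,8-dien-1-yl]-3-hydroxy-2-methyl-6,8-bis(triisopropylsilyloxy)-2,3-dihydronaphthalene-1,4-dione | CC(C)=CCC/C(C)=C/CC(C[C@]1(O)C(=O)c2cc(O[Si](C(C)C)(C(C)C)C(C)C)cc(O[Si](C(C)C)(C(C)C)C(C)C)c2C(=O)[C@]1(C)Cl)=C(C)C
F2 | step 15 | (2S,3R) enantiomer of F1 | CC(C)=CCC/C(C)=C/CC(C[C@@]1(O)C(=O)c2cc(O[Si](C(C)C)(C(C)C)C(C)C)cc(O[Si](C(C)C)(C(C)C)C(C)C)c2C(=O)[C@@]1(C)Cl)=C(C)C
F3 | step 14 | (6E)-1-{2-[(1Z)-2-chloro-1-(trimethylsilyloxy)prop-1-en-1-yl]-3,5-bis(triisopropylsilyloxy)phenyl}-7,11-dimethyl-4-(propan-2-ylidene)-2-(triethylsilyloxy)dodeca-6,10-dien-1-one | C/C(Cl)=C(/O[Si](C)(C)C)c1c(O[Si](C(C)C)(C(C)C)C(C)C)cc(O[Si](C(C)C)(C(C)C)C(C)C)cc1C(=O)C(O[Si](CC)(CC)CC)CC(C/C=C(\C)CCC=C(C)C)=C(C)C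
F4 | step 13 | 1-[2-bromo-4,6-bis(triisopropylsilyloxy)phenyl]-2-chloropropan-1-one | CC(Cl)C(=O)c1c(Br)cc(O[Si](C(C)C)(C(C)C)C(C)C)cc1O[Si](C(C)C)(C(C)C)C(C)C
F5 | step 13 | {[(1Z)-1-[2-bromo-4,6-bis(triisopropylsilyloxy)phenyl]-2-chloroprop-1-en-1-yl]oxy}trimethylsilane | C/C(Cl)=C(/O[Si](C)(C)C)c1c(Br)cc(O[Si](C(C)C)(C(C)C)C(C)C)cc1O[Si](C(C)C)(C(C)C)C(C)C
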